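## Retrosynthetic overview

1. Target 40 ⇐ O-debenzylation of 39 ⇐ three separate Mitsunobu esterifications with amino alcohol 30, one equivalent per step and each with inversion at C6: the C3 acid 19, then the C1 acid 32, then the side-chain acid 38.
2. Side chain ⇐ B-alkyl Suzuki coupling of ethenylcyclobutane 33 with (E)-enol triflate 35, which makes the side-chain C–C bond and fixes the (E)-enoate.
3. Cyclobutane 18 ⇐ prochiral formyl diester 12 by two Pd-catalysed, transient-imine-directed C–H couplings on the formyl face (enantioselective arylation with 4, then ethenylation). The formyl group then becomes the C-methyl group, and C3 is set by epimerisation.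
4. Amino alcohol 30 ⇐ enone 26 ⇐ enyne 25 by Pauson–Khand cyclisation; the one controlling stereocentre comes from a Cu-catalysed asymmetric allylic methylation of 24.
5. Ring order: the cyclobutane is bought in (5) and never opened. In 30 the piperidine and cyclopentenone rings close together in the Pauson–Khand step.

Assumption: the sense of induction shown for L-tert-leucine (step 9) and (S,S)-Taniaphos (step 16) is taken by analogy; if a first run gives the antipode, the mirror-image amino acid or ligand is used.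

## Route

**Aryl iodide 4**

Step 1
Reactants: 1 benzene-1,2-diol
Product: 2 2-methoxyphenol
Conditions: MeI (1.0 equiv.), K2CO3 (1.0 equiv.), acetone, 56 °C
Reagents that add atoms: iodomethane (CI)
Why: Williamson ether synthesis with one equivalent of MeI gives the mono-methyl ether, which is separated from catechol and the dimethyl ether.

Step 2
Reactants: 2 2-methoxyphenol
Product: 3 4-iodo-2-methoxyphenol
Conditions: N-iodosuccinimide (1.05 equiv.), TsOH (5 mol%), MeCN, 0→25 °C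
Reagents that add atoms: N-iodosuccinimide (O=C1CCC(=O)N1I)
Why: Electrophilic aromatic iodination goes para to the free hydroxyl group, the stronger director.

Step 3
Reactants: 3 4-iodo-2-methoxyphenol
Product: 4 1-(benzyloxy)-4-iodo-2-methoxybenzene
Conditions: BnBr (1.1 equiv.), K2CO3 (1.5 equiv.), DMF, 25 °C
Reagents that add atoms: benzyl bromide (BrCc1ccccc1)
Why: Williamson benzylation protects the phenol against the acidic, basic and Mitsunobu conditions that follow.

**Cyclobutane core**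

Step 4
Reactants: 5 3-methylidenecyclobutane-1-carboxylic acid
Product: 6 methyl 3-methylidenecyclobutane-1-carboxylate
Conditions: MeI (1.2 equiv.), K2CO3 (1.5 equiv.), DMF, 25 °C
Reagents that add atoms: iodomethane (CI)
Why: Carboxylate O-alkylation (SN2) masks the acid without touching the exocyclic alkene.

Step 5
Reactants: 6 methyl 3-methylidenecyclobutane-1-carboxylate
Product: 8 methyl 3-(hydroxymethyl)cyclobutane-1-carboxylate, via alkylborane 7 (not isolated)
Conditions: 9-BBN (1.1 equiv.), THF, 0→25 °C; then 30% H2O2, 3 M aq. NaOAc, 0→25 °C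
Reagents that add atoms: hydrogen peroxide (OO)
Why: Anti-Markovnikov hydroboration–oxidation puts the hydroxyl on the exocyclic carbon; the cis/trans ratio at C3 is irrelevant because this centre is equilibrated in step 12.

Step 6
Reactants: 8 methyl 3-(hydroxymethyl)cyclobutane-1-carboxylate
Product: 9 3-(methoxycarbonyl)cyclobutane-1-carboxylic acid
Conditions: TEMPO (10 mol%), PhI(OAc)2 (2.2 equiv.), MeCN/H2O (1:1), 25 °C
Reagents that add atoms: water (O)
Why: TEMPO/PhI(OAc)2 oxidation takes the primary alcohol through the aldehyde hydrate to the acid.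

Step 7
Reactants: 9 3-(methoxycarbonyl)cyclobutane-1-carboxylic acid
Product: 10 dimethyl cyclobutane-1,3-dicarboxylate
Conditions: MeI (1.2 equiv.), K2CO3 (1.5 equiv.), DMF, 25 °C
Reagents that add atoms: iodomethane (CI)
Why: SN2 esterification gives a diester whose two α-positions are constitutionally equivalent, so the next mono-enolisation has no regiochemical issue.

Step 8
Reactants: 10 dimethyl cyclobutane-1,3-dicarboxylate
Product: 12 dimethyl 1-formylcyclobutane-1,3-dicarboxylate, via lithium enolate 11 (not isolated)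
Conditions: LiN(i-Pr)2 (1.05 equiv.), THF, −78 °C; then HCO2CH2CF3 (1.5 equiv.), −78 °C; AcOH quench at −78 °C
Reagents that add atoms: 2,2,2-trifluoroethyl formate (O=COCC(F)(F)F)
Why: Claisen-type C-formylation of the mono-enolate, quenched cold so that the weakly nucleophilic trifluoroethoxide cannot reverse it, gives a non-enolisable formyl ester whose formyl carbon is the future C-methyl group.

Step 9
Reactants: 12 dimethyl 1-formylcyclobutane-1,3-dicarboxylate; 4 1-(benzyloxy)-4-iodo-2-methoxybenzene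
Product: 13 dimethyl (1R,2S)-2-[4-(benzyloxy)-3-methoxyphenyl]-1-formylcyclobutane-1,3-dicarboxylate
Conditions: 4 (1.2 equiv.), Pd(OAc)2 (10 mol%), L-tert-leucine (30 mol%), 3-nitro-5-(trifluoromethyl)pyridin-2(1H)-one (50 mol%), AgOCOCF3 (1.5 equiv.), (CF3)2CHOH/AcOH (9:1), 90 °C
Reagents that add atoms: none
Why: Proposed new method: enantioselective desymmetrising β-methylene C–H arylation of a cyclobutanecarbaldehyde by a chiral transient directing group — the aldehyde condenses reversibly with L-tert-leucine to an imino-carboxylate that chelates divalent palladium, pyridone-assisted concerted metalation–deprotonation can reach only a ring C–H on the formyl face, the tert-butyl group of the amino acid selects one of the two enantiotopic CH2 groups, and oxidative addition of 4 (tetravalent palladium), C–C reductive elimination and imine hydrolysis place the aryl group cis to the formyl group, fixing C1 (R) and C2 (S) together; closest known reaction type: chiral amino-acid transient-directing-group β-C–H arylation of cyclobutyl ketones and transient-directing-group β-arylation of α-quaternary aldehydes.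

Step 10
Reactants: 13 dimethyl (1R,2S)-2-[4-(benzyloxy)-3-methoxyphenyl]-1-formylcyclobutane-1,3-dicarboxylate; 14 iodoethene
Product: 15 dimethyl (1R,2S,4S)-2-[4-(benzyloxy)-3-methoxyphenyl]-4-ethenyl-1-formylcyclobutane-1,3-dicarboxylate
Conditions: 14 (3 equiv.), Pd(OAc)2 (10 mol%), glycine (40 mol%), 3-nitro-5-(trifluoromethyl)pyridin-2(1H)-one (50 mol%), AgOCOCF3 (2 equiv.), (CF3)2CHOH/AcOH (9:1), 80 °C, sealed tube
Reagents that add atoms: none
Why: Proposed new method: transient-imine-directed C(sp3)–H alkenylation — the glycine imine of 13 can palladate only the one remaining ring C–H cis to the formyl group (C4), and the palladacycle is intercepted by iodoethene (oxidative addition to tetravalent palladium, C(sp3)–C(sp2) reductive elimination, iodide removed as AgI), so the ethenyl group is delivered cis to formyl and aryl (C4 S); closest known reaction type: alkenyl-iodide coupling of 8-aminoquinoline-amide-directed cyclobutyl palladacycles and transient-directing-group β-arylation of aldehydes.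

Step 11
Reactants: 15 dimethyl (1R,2S,4S)-2-[4-(benzyloxy)-3-methoxyphenyl]-4-ethenyl-1-formylcyclobutane-1,3-dicarboxylate
Product: 17 dimethyl (1R,2S,4S)-2-[4-(benzyloxy)-3-methoxyphenyl]-4-ethenyl-1-methylcyclobutane-1,3-dicarboxylate, via tosylhydrazone 16 (not isolated)
Conditions: TsNHNH2 (1.3 equiv.), MeOH, 50 °C; solvent exchange; catecholborane (3 equiv.), CHCl3, 0→25 °C; then NaOAc·3H2O (5 equiv.), 60 °C
Reagents that add atoms: none
Why: Tosylhydrazone formation and Kabalka reduction (C=N reduction, then acetate-induced loss of sulfinate and N2) turn CHO into CH3 without touching the quaternary centre, so the methyl group inherits the cis relationship to aryl and ethenyl.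

Step 12
Reactants: 17 dimethyl (1R,2S,4S)-2-[4-(benzyloxy)-3-methoxyphenyl]-4-ethenyl-1-methylcyclobutane-1,3-dicarboxylate
Product: 18 dimethyl (1R,2S,3S,4S)-2-[4-(benzyloxy)-3-methoxyphenyl]-4-ethenyl-1-methylcyclobutane-1,3-dicarboxylate
Conditions: NaOMe (0.3 equiv.), MeOH, 40 °C
Reagents that add atoms: none
Why: Thermodynamic epimerisation by reversible α-deprotonation moves the C3 ester trans to both flanking groups (aryl and ethenyl), setting C3 (S) and converging both C3 epimers; C1 is quaternary and C2/C4 carry no acidic hydrogen.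

Step 13
Reactants: 18 dimethyl (1R,2S,3S,4S)-2-[4-(benzyloxy)-3-methoxyphenyl]-4-ethenyl-1-methylcyclobutane-1,3-dicarboxylate
Product: 19 1-methyl hydrogen (1R,2S,3S,4S)-2-[4-(benzyloxy)-3-methoxyphenyl]-4-ethenyl-1-methylcyclobutane-1,3-dicarboxylate
Conditions: LiOH·H2O (2.0 equiv.), THF/H2O (3:1), 25 °C; then 1 M HCl to pH 3
Reagents that add atoms: lithium hydroxide ([Li+].[OH-])
Why: Chemoselective saponification (acyl-oxygen cleavage) hydrolyses the secondary C3 ester at room temperature, while the α-quaternary C1 ester, shielded by the C1 methyl group and both ring neighbours, needs heat and stays intact; C3 is already in its thermodynamic configuration.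

**Amino alcohol 30**

Step 14
Reactants: 20 but-2-yn-1-amine
Product: 21 methyl but-2-yn-1-ylcarbamate
Conditions: ClCO2Me (1.1 equiv.), Et3N (1.2 equiv.), CH2Cl2, 0 °C
Reagents that add atoms: methyl chloroformate (COC(=O)Cl)
Why: N-acylation gives a carbamate that tolerates the cobalt chemistry and whose carbonyl carbon later becomes the N-methyl group.

Step 15
Reactants: 21 methyl but-2-yn-1-ylcarbamate; 22 (2E)-1,4-dibromobut-2-ene
Product: 24 methyl [(2E)-4-bromobut-2-en-1-yl](but-2-yn-1-yl)carbamate, via sodium salt 23 (not isolated)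
Conditions: NaH (1.1 equiv.), DMF, 0 °C; then 22 (3 equiv.), 0→25 °C
Reagents that add atoms: none
Why: SN2 N-alkylation of the carbamate anion with excess dibromide stops at mono-substitution.

Step 16
Reactants: 24 methyl [(2E)-4-bromobut-2-en-1-yl](but-2-yn-1-yl)carbamate
Product: 25 methyl (but-2-yn-1-yl)[(2R)-2-methylbut-3-en-1-yl]carbamate
Conditions: MeMgBr (1.3 equiv.), CuBr·SMe2 (3 mol%), (S,S)-Taniaphos (3.6 mol%), CH2Cl2, −75 °C
Reagents that add atoms: methylmagnesium bromide (C[Mg]Br)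
Why: Copper-catalysed asymmetric allylic alkylation (SN2′) with the Grignard reagent creates the C-methyl stereocentre (R) under ligand control.

Step 17
Reactants: 25 methyl (but-2-yn-1-yl)[(2R)-2-methylbut-3-en-1-yl]carbamate
Product: 26 methyl (4R,4aR)-4,7-dimethyl-6-oxo-1,3,4,4a,5,6-hexahydro-2H-cyclopenta[c]pyridine-2-carboxylate
Conditions: Co2(CO)8 (10 mol%), tetramethylthiourea (60 mol%), CO (1 atm), toluene, 70 °C
Reagents that add atoms: carbon monoxide ([C-]#[O+])
Why: Intramolecular Pauson–Khand [2+2+1] cycloaddition closes the piperidine and cyclopentenone rings at once; the allylic methyl sits pseudo-equatorial in the chair-like metallacycle, which places H-4a cis to the 4-methyl group (4aR).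

Step 18
Reactants: 26 methyl (4R,4aR)-4,7-dimethyl-6-oxo-1,3,4,4a,5,6-hexahydro-2H-cyclopenta[c]pyridine-2-carboxylate
Product: 28 methyl (4R,4aR,7R,7aS)-4,7-dimethyl-6-oxooctahydro-2H-cyclopenta[c]pyridine-2-carboxylate, via epimeric ketone 27 (not isolated)
Conditions: H2 (4 atm), 10% Pd/C, EtOAc, 25 °C; filter; then K2CO3 (0.5 equiv.), MeOH, 25 °C
Reagents that add atoms: none
Why: Heterogeneous hydrogenation adds H2 to the enone face that carries H-4a (cis ring fusion, 7aS), and base then epimerises the α-carbon C7 to the more stable trans-2,3-disubstituted cyclopentanone (7R).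

Step 19
Reactants: 28 methyl (4R,4aR,7R,7aS)-4,7-dimethyl-6-oxooctahydro-2H-cyclopenta[c]pyridine-2-carboxylate
Product: 29 methyl (4R,4aR,6S,7R,7aS)-6-hydroxy-4,7-dimethyloctahydro-2H-cyclopenta[c]pyridine-2-carboxylate
Conditions: LiBH(s-Bu)3 (1.3 equiv.), THF, −78 °C; then aq. NaOH, H2O2, 0 °C
Reagents that add atoms: none
Why: The bulky hydride attacks the ketone anti to the adjacent 7-methyl group, giving the alcohol cis to it (6S), which is the epimer needed for the later Mitsunobu inversions.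

Step 20
Reactants: 29 methyl (4R,4aR,6S,7R,7aS)-6-hydroxy-4,7-dimethyloctahydro-2H-cyclopenta[c]pyridine-2-carboxylate
Product: 30 (4R,4aR,6S,7R,7aS)-2,4,7-trimethyloctahydro-1H-cyclopenta[c]pyridin-6-ol
Conditions: LiAlH4 (3 equiv.), THF, 0 °C→reflux; Fieser work-up
Reagents that add atoms: none
Why: LiAlH4 reduces the methyl carbamate to the N-methyl amine without affecting any stereocentre.

**Assembly**

Step 21
Reactants: 19 1-methyl hydrogen (1R,2S,3S,4S)-2-[4-(benzyloxy)-3-methoxyphenyl]-4-ethenyl-1-methylcyclobutane-1,3-dicarboxylate; 30 (4R,4aR,6S,7R,7aS)-2,4,7-trimethyloctahydro-1H-cyclopenta[c]pyridin-6-ol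
Product: 31 1-methyl 3-[(4R,4aR,6R,7R,7aS)-2,4,7-trimethyloctahydro-1H-cyclopenta[c]pyridin-6-yl] (1R,2S,3S,4S)-2-[4-(benzyloxy)-3-methoxyphenyl]-4-ethenyl-1-methylcyclobutane-1,3-dicarboxylate
Conditions: 30 (1.1 equiv.), PPh3 (1.5 equiv.), diisopropyl azodicarboxylate (1.5 equiv.), THF, 0→25 °C
Reagents that add atoms: none
Why: Mitsunobu esterification: the C3 carboxylate displaces the phosphonium-activated C6 oxygen of one equivalent of 30 in an SN2 reaction with inversion (6S→6R), so this carbinol centre arrives in the target configuration.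

Step 22
Reactants: 31 1-methyl 3-[(4R,4aR,6R,7R,7aS)-2,4,7-trimethyloctahydro-1H-cyclopenta[c]pyridin-6-yl] (1R,2S,3S,4S)-2-[4-(benzyloxy)-3-methoxyphenyl]-4-ethenyl-1-methylcyclobutane-1,3-dicarboxylate
Product: 32 3-[(4R,4aR,6R,7R,7aS)-2,4,7-trimethyloctahydro-1H-cyclopenta[c]pyridin-6-yl] hydrogen (1R,2S,3S,4S)-2-[4-(benzyloxy)-3-methoxyphenyl]-4-ethenyl-1-methylcyclobutane-1,3-dicarboxylate
Conditions: n-PrSLi (5 equiv.), HMPA, 25 °C; then sat. aq. NH4Cl
Reagents that add atoms: none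
Why: SN2 dealkylation of the hindered methyl ester: the thiolate attacks the unhindered O-methyl carbon, not the shielded carbonyl, so the C1 carboxylate is released while the secondary-alkyl C3 ester, the benzyl ether and the aryl methyl ether are untouched at room temperature.

Step 23
Reactants: 32 3-[(4R,4aR,6R,7R,7aS)-2,4,7-trimethyloctahydro-1H-cyclopenta[c]pyridin-6-yl] hydrogen (1R,2S,3S,4S)-2-[4-(benzyloxy)-3-methoxyphenyl]-4-ethenyl-1-methylcyclobutane-1,3-dicarboxylate; 30 (4R,4aR,6S,7R,7aS)-2,4,7-trimethyloctahydro-1H-cyclopenta[c]pyridin-6-ol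
Product: 33 bis[(4R,4aR,6R,7R,7aS)-2,4,7-trimethyloctahydro-1H-cyclopenta[c]pyridin-6-yl] (1R,2S,3S,4S)-2-[4-(benzyloxy)-3-methoxyphenyl]-4-ethenyl-1-methylcyclobutane-1,3-dicarboxylate
Conditions: 30 (1.2 equiv.), PPh3 (2.0 equiv.), diisopropyl azodicarboxylate (2.0 equiv.), toluene, 0→40 °C
Reagents that add atoms: none
Why: Mitsunobu esterification: the α-quaternary C1 carboxylate reacts as an O-nucleophile, so its own steric bulk matters little, and it displaces the activated C6 oxygen of a second equivalent of 30 with inversion (6S→6R), on the face away from the 7-methyl group.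

Step 24
Reactants: 34 methyl 3-oxobutanoate
Product: 35 methyl (2E)-3-{[(trifluoromethyl)sulfonyl]oxy}but-2-enoate
Conditions: (CF3SO2)2O (1.5 equiv.), 25% aq. Me4NOH (5 equiv.), hexanes, 5–10 °C
Reagents that add atoms: trifluoromethanesulfonic anhydride (O=S(=O)(OS(=O)(=O)C(F)(F)F)C(F)(F)F)
Why: O-triflation of the non-chelated tetramethylammonium enolate gives the (E)-enol triflate, with the triflate trans to the ester.

Step 25
Reactants: 33 bis[(4R,4aR,6R,7R,7aS)-2,4,7-trimethyloctahydro-1H-cyclopenta[c]pyridin-6-yl] (1R,2S,3S,4S)-2-[4-(benzyloxy)-3-methoxyphenyl]-4-ethenyl-1-methylcyclobutane-1,3-dicarboxylate; 35 methyl (2E)-3-{[(trifluoromethyl)sulfonyl]oxy}but-2-enoate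
Product: 37 bis[(4R,4aR,6R,7R,7aS)-2,4,7-trimethyloctahydro-1H-cyclopenta[c]pyridin-6-yl] (1R,2S,3S,4S)-2-[4-(benzyloxy)-3-methoxyphenyl]-4-[(3E)-5-methoxy-3-methyl-5-oxopent-3-en-1-yl]-1-methylcyclobutane-1,3-dicarboxylate, via alkylborane 36 (not isolated)
Conditions: 9-BBN (3 equiv.), THF, 60 °C; then 35 (1.5 equiv.), PdCl2(dppf) (5 mol%), 3 M aq. K3PO4 (3 equiv.), DMF, 25→45 °C
Reagents that add atoms: none
Why: B-alkyl Suzuki–Miyaura coupling: anti-Markovnikov hydroboration of the ethenyl group (excess borane and heat offset reversible amine–borane complexation), then stereoretentive coupling with the (E)-enol triflate, gives the (E)-trisubstituted enoate.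

Step 26
Reactants: 37 bis[(4R,4aR,6R,7R,7aS)-2,4,7-trimethyloctahydro-1H-cyclopenta[c]pyridin-6-yl] (1R,2S,3S,4S)-2-[4-(benzyloxy)-3-methoxyphenyl]-4-[(3E)-5-methoxy-3-methyl-5-oxopent-3-en-1-yl]-1-methylcyclobutane-1,3-dicarboxylate
Product: 38 bis[(4R,4aR,6R,7R,7aS)-2,4,7-trimethyloctahydro-1H-cyclopenta[c]pyridin-6-yl] (1R,2S,3S,4S)-2-[4-(benzyloxy)-3-methoxyphenyl]-4-[(3E)-4-carboxy-3-methylbut-3-en-1-yl]-1-methylcyclobutane-1,3-dicarboxylate
Conditions: Me3SnOH (5 equiv.), ClCH2CH2Cl, 70 °C; then 0.5 M HCl to pH 6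
Reagents that add atoms: trimethyltin hydroxide (C[Sn](C)(C)O)
Why: Trimethyltin hydroxide ester hydrolysis is selective for the unhindered methyl ester, so the side-chain enoate is cleaved while the two hindered secondary-alkyl ring esters and the (E)-alkene stay intact.

Step 27
Reactants: 38 bis[(4R,4aR,6R,7R,7aS)-2,4,7-trimethyloctahydro-1H-cyclopenta[c]pyridin-6-yl] (1R,2S,3S,4S)-2-[4-(benzyloxy)-3-methoxyphenyl]-4-[(3E)-4-carboxy-3-methylbut-3-en-1-yl]-1-methylcyclobutane-1,3-dicarboxylate; 30 (4R,4aR,6S,7R,7aS)-2,4,7-trimethyloctahydro-1H-cyclopenta[c]pyridin-6-ol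
Product: 39 bis[(4R,4aR,6R,7R,7aS)-2,4,7-trimethyloctahydro-1H-cyclopenta[c]pyridin-6-yl] (1R,2S,3S,4S)-2-[4-(benzyloxy)-3-methoxyphenyl]-1-methyl-4-[(3E)-3-methyl-5-oxo-5-{[(4R,4aR,6R,7R,7aS)-2,4,7-trimethyloctahydro-1H-cyclopenta[c]pyridin-6-yl]oxy}pent-3-en-1-yl]cyclobutane-1,3-dicarboxylate
Conditions: 30 (1.2 equiv.), PPh3 (1.5 equiv.), diisopropyl azodicarboxylate (1.5 equiv.), THF, 0→25 °C
Reagents that add atoms: none
Why: Mitsunobu esterification: the unhindered enoic carboxylate displaces the activated C6 oxygen of a third equivalent of 30 with inversion (6S→6R), completing the tris-ester without disturbing the (E)-alkene.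

Step 28
Reactants: 39 bis[(4R,4aR,6R,7R,7aS)-2,4,7-trimethyloctahydro-1H-cyclopenta[c]pyridin-6-yl] (1R,2S,3S,4S)-2-[4-(benzyloxy)-3-methoxyphenyl]-1-methyl-4-[(3E)-3-methyl-5-oxo-5-{[(4R,4aR,6R,7R,7aS)-2,4,7-trimethyloctahydro-1H-cyclopenta[c]pyridin-6-yl]oxy}pent-3-en-1-yl]cyclobutane-1,3-dicarboxylate
Product: 40 CNP0251577.2
Conditions: BCl3 (8 equiv.), pentamethylbenzene (5 equiv.), CH2Cl2, −78 °C; then MeOH, aq. NaHCO3
Reagents that add atoms: none
Why: Lewis-acid debenzylation with a non-basic benzyl-cation scavenger at −78 °C frees the phenol while the three esters, the enoate, the methyl ether and the amines (as reversible BCl3 adducts) stay intact.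

## Compound list

1 | benzene-1,2-diol (catechol) | Oc1ccccc1O | starting material
2 | 2-methoxyphenol | COc1ccccc1O | intermediate
3 | 4-iodo-2-methoxyphenol | COc1cc(I)ccc1O | intermediate
4 | 1-(benzyloxy)-4-iodo-2-methoxybenzene | COc1cc(I)ccc1OCc1ccccc1 | intermediate
5 | 3-methylidenecyclobutane-1-carboxylic acid | C=C1CC(C1)C(=O)O | starting material
6 | methyl 3-methylidenecyclobutane-1-carboxylate | C=C1CC(C1)C(=O)OC | intermediate
7 | methyl 3-[(9-borabicyclo[3.3.1]nonan-9-yl)methyl]cyclobutane-1-carboxylate (not isolated) | COC(=O)C1CC(CB2C3CCCC2CCC3)C1 | intermediate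
8 | methyl 3-(hydroxymethyl)cyclobutane-1-carboxylate (cis/trans mixture, both achiral) | OCC1CC(C1)C(=O)OC | intermediate
9 | 3-(methoxycarbonyl)cyclobutane-1-carboxylic acid (cis/trans mixture) | OC(=O)C1CC(C1)C(=O)OC | intermediate
10 | dimethyl cyclobutane-1,3-dicarboxylate (cis/trans mixture) | COC(=O)C1CC(C1)C(=O)OC | intermediate
11 | lithium enolate of 10 (not isolated) | [Li+].[O-]C(OC)=C1CC(C1)C(=O)OC | intermediate
12 | dimethyl 1-formylcyclobutane-1,3-dicarboxylate (two achiral C3 epimers) | O=CC1(CC(C1)C(=O)OC)C(=O)OC | intermediate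
13 | dimethyl (1R,2S)-2-[4-(benzyloxy)-3-methoxyphenyl]-1-formylcyclobutane-1,3-dicarboxylate (aryl cis to formyl; both C3 epimers) | COc1cc([C@@H]2C(C(=O)OC)C[C@@]2(C=O)C(=O)OC)ccc1OCc1ccccc1 | intermediate
14 | iodoethene | C=CI | starting material
15 | dimethyl (1R,2S,4S)-2-[4-(benzyloxy)-3-methoxyphenyl]-4-ethenyl-1-formylcyclobutane-1,3-dicarboxylate (aryl, ethenyl and formyl mutually cis; both C3 epimers) | COc1cc([C@@H]2C(C(=O)OC)[C@H](C=C)[C@@]2(C=O)C(=O)OC)ccc1OCc1ccccc1 | intermediate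
16 | N-tosylhydrazone of 15 (not isolated) | COc1cc([C@@H]2C(C(=O)OC)[C@H](C=C)[C@@]2(C=NNS(=O)(=O)c3ccc(C)cc3)C(=O)OC)ccc1OCc1ccccc1 | intermediate
17 | dimethyl (1R,2S,4S)-2-[4-(benzyloxy)-3-methoxyphenyl]-4-ethenyl-1-methylcyclobutane-1,3-dicarboxylate (both C3 epimers) | COc1cc([C@@H]2C(C(=O)OC)[C@H](C=C)[C@@]2(C)C(=O)OC)ccc1OCc1ccccc1 | intermediate
18 | dimethyl (1R,2S,3S,4S)-2-[4-(benzyloxy)-3-methoxyphenyl]-4-ethenyl-1-methylcyclobutane-1,3-dicarboxylate (aryl, ethenyl, methyl on one face; both esters on the other) | COc1cc([C@@H]2[C@@H](C(=O)OC)[C@H](C=C)[C@@]2(C)C(=O)OC)ccc1OCc1ccccc1 | intermediate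
19 | 1-methyl hydrogen (1R,2S,3S,4S)-2-[4-(benzyloxy)-3-methoxyphenyl]-4-ethenyl-1-methylcyclobutane-1,3-dicarboxylate (C3 carboxylic acid free, C1 methyl ester kept) | COc1cc([C@@H]2[C@@H](C(=O)O)[C@H](C=C)[C@@]2(C)C(=O)OC)ccc1OCc1ccccc1 | intermediate
20 | but-2-yn-1-amine | CC#CCN | starting material
21 | methyl but-2-yn-1-ylcarbamate | CC#CCNC(=O)OC | intermediate
22 | (2E)-1,4-dibromobut-2-ene | BrC/C=C/CBr | starting material
23 | sodium salt of 21 (not isolated) | [Na+].CC#CC[N-]C(=O)OC | intermediate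
24 | methyl [(2E)-4-bromobut-2-en-1-yl](but-2-yn-1-yl)carbamate | COC(=O)N(CC#CC)C/C=C/CBr | intermediate
25 | methyl (but-2-yn-1-yl)[(2R)-2-methylbut-3-en-1-yl]carbamate | COC(=O)N(CC#CC)C[C@H](C)C=C | intermediate
26 | methyl (4R,4aR)-4,7-dimethyl-6-oxo-1,3,4,4a,5,6-hexahydro-2H-cyclopenta[c]pyridine-2-carboxylate | O=C1C[C@H]2C(=C1C)CN(C(=O)OC)C[C@@H]2C | intermediate
27 | methyl (4R,4aR,7S,7aS)-4,7-dimethyl-6-oxooctahydro-2H-cyclopenta[c]pyridine-2-carboxylate (not isolated) | O=C1C[C@H]2[C@H](CN(C(=O)OC)C[C@@H]2C)[C@@H]1C | intermediate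
28 | methyl (4R,4aR,7R,7aS)-4,7-dimethyl-6-oxooctahydro-2H-cyclopenta[c]pyridine-2-carboxylate | O=C1C[C@H]2[C@H](CN(C(=O)OC)C[C@@H]2C)[C@H]1C | intermediate
29 | methyl (4R,4aR,6S,7R,7aS)-6-hydroxy-4,7-dimethyloctahydro-2H-cyclopenta[c]pyridine-2-carboxylate | O[C@H]1C[C@H]2[C@H](CN(C(=O)OC)C[C@@H]2C)[C@H]1C | intermediate
30 | (4R,4aR,6S,7R,7aS)-2,4,7-trimethyloctahydro-1H-cyclopenta[c]pyridin-6-ol (cis-fused; OH cis to 7-methyl) | O[C@H]1C[C@H]2[C@H](CN(C)C[C@@H]2C)[C@H]1C | intermediate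
31 | 1-methyl 3-[(4R,4aR,6R,7R,7aS)-2,4,7-trimethyloctahydro-1H-cyclopenta[c]pyridin-6-yl] (1R,2S,3S,4S)-2-[4-(benzyloxy)-3-methoxyphenyl]-4-ethenyl-1-methylcyclobutane-1,3-dicarboxylate | COc1cc([C@@H]2[C@@H](C(=O)O[C@@H]3C[C@H]4[C@H](CN(C)C[C@@H]4C)[C@H]3C)[C@H](C=C)[C@@]2(C)C(=O)OC)ccc1OCc1ccccc1 | intermediate
32 | 3-[(4R,4aR,6R,7R,7aS)-2,4,7-trimethyloctahydro-1H-cyclopenta[c]pyridin-6-yl] hydrogen (1R,2S,3S,4S)-2-[4-(benzyloxy)-3-methoxyphenyl]-4-ethenyl-1-methylcyclobutane-1,3-dicarboxylate (C1 carboxylic acid free) | COc1cc([C@@H]2[C@@H](C(=O)O[C@@H]3C[C@H]4[C@H](CN(C)C[C@@H]4C)[C@H]3C)[C@H](C=C)[C@@]2(C)C(=O)O)ccc1OCc1ccccc1 | intermediate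
33 | bis[(4R,4aR,6R,7R,7aS)-2,4,7-trimethyloctahydro-1H-cyclopenta[c]pyridin-6-yl] (1R,2S,3S,4S)-2-[4-(benzyloxy)-3-methoxyphenyl]-4-ethenyl-1-methylcyclobutane-1,3-dicarboxylate | COc1cc([C@@H]2[C@@H](C(=O)O[C@@H]3C[C@H]4[C@H](CN(C)C[C@@H]4C)[C@H]3C)[C@H](C=C)[C@@]2(C)C(=O)O[C@@H]2C[C@H]3[C@H](CN(C)C[C@@H]3C)[C@H]2C)ccc1OCc1ccccc1 | intermediate
34 | methyl 3-oxobutanoate | CC(=O)CC(=O)OC | starting material
35 | methyl (2E)-3-{[(trifluoromethyl)sulfonyl]oxy}but-2-enoate | C/C(=C\C(=O)OC)OS(=O)(=O)C(F)(F)F | intermediate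
36 | B-alkyl-9-BBN derivative of 33 (not isolated) | COc1cc([C@@H]2[C@@H](C(=O)O[C@@H]3C[C@H]4[C@H](CN(C)C[C@@H]4C)[C@H]3C)[C@H](CCB3C4CCCC3CCC4)[C@@]2(C)C(=O)O[C@@H]2C[C@H]3[C@H](CN(C)C[C@@H]3C)[C@H]2C)ccc1OCc1ccccc1 | intermediate
37 | bis[(4R,4aR,6R,7R,7aS)-2,4,7-trimethyloctahydro-1H-cyclopenta[c]pyridin-6-yl] (1R,2S,3S,4S)-2-[4-(benzyloxy)-3-methoxyphenyl]-4-[(3E)-5-methoxy-3-methyl-5-oxopent-3-en-1-yl]-1-methylcyclobutane-1,3-dicarboxylate | COc1cc([C@@H]2[C@@H](C(=O)O[C@@H]3C[C@H]4[C@H](CN(C)C[C@@H]4C)[C@H]3C)[C@H](CC/C(C)=C/C(=O)OC)[C@@]2(C)C(=O)O[C@@H]2C[C@H]3[C@H](CN(C)C[C@@H]3C)[C@H]2C)ccc1OCc1ccccc1 | intermediate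
38 | bis[(4R,4aR,6R,7R,7aS)-2,4,7-trimethyloctahydro-1H-cyclopenta[c]pyridin-6-yl] (1R,2S,3S,4S)-2-[4-(benzyloxy)-3-methoxyphenyl]-4-[(3E)-4-carboxy-3-methylbut-3-en-1-yl]-1-methylcyclobutane-1,3-dicarboxylate | COc1cc([C@@H]2[C@@H](C(=O)O[C@@H]3C[C@H]4[C@H](CN(C)C[C@@H]4C)[C@H]3C)[C@H](CC/C(C)=C/C(=O)O)[C@@]2(C)C(=O)O[C@@H]2C[C@H]3[C@H](CN(C)C[C@@H]3C)[C@H]2C)ccc1OCc1ccccc1 | intermediate
39 | O-benzyl ether of the target: bis[(4R,4aR,6R,7R,7aS)-2,4,7-trimethyloctahydro-1H-cyclopenta[c]pyridin-6-yl] (1R,2S,3S,4S)-2-[4-(benzyloxy)-3-methoxyphenyl]-1-methyl-4-[(3E)-3-methyl-5-oxo-5-{[(4R,4aR,6R,7R,7aS)-2,4,7-trimethyloctahydro-1H-cyclopenta[c]pyridin-6-yl]oxy}pent-3-en-1-yl]cyclobutane-1,3-dicarboxylate | COc1cc([C@@H]2[C@@H](C(=O)O[C@@H]3C[C@H]4[C@H](CN(C)C[C@@H]4C)[C@H]3C)[C@H](CC/C(C)=C/C(=O)O[C@@H]3C[C@H]4[C@H](CN(C)C[C@@H]4C)[C@H]3C)[C@@]2(C)C(=O)O[C@@H]2C[C@H]3[C@H](CN(C)C[C@@H]3C)[C@H]2C)ccc1OCc1ccccc1 | intermediate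
40 | CNP0251577.2: the (1R,2S,3S,4S)-cyclobutane tris-ester of 39 with a free 4-hydroxy-3-methoxyphenyl group | COc1cc([C@@H]2[C@@H](C(=O)O[C@@H]3C[C@H]4[C@H](CN(C)C[C@@H]4C)[C@H]3C)[C@H](CC/C(C)=C/C(=O)O[C@@H]3C[C@H]4[C@H](CN(C)C[C@@H]4C)[C@H]3C)[C@@]2(C)C(=O)O[C@@H]2C[C@H]3[C@H](CN(C)C[C@@H]3C)[C@H]2C)ccc1O | target

## Step count and risk

Total step count: 28. Longest linear sequence: 17 steps (steps 4–13, 21–23, 25–28), which is 61% of the total. The other branches are 3 steps (aryl iodide, steps 1–3), 7 steps (amino alcohol, steps 14–20, used once each in steps 21, 23 and 27) and 1 step (enol triflate, step 24).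

Three steps most likely to fail:

Step 9 (new method; mono-selectivity and enantioselectivity on this aldehyde are unproven). The fallback uses known chemistry, sets out from 10 and returns at 13. The lithium enolate of 10 is trapped with 2,3,5,6-tetrafluoro-4-(trifluoromethyl)phenyl isocyanate to give dimethyl 1-{[2,3,5,6-tetrafluoro-4-(trifluoromethyl)phenyl]carbamoyl}cyclobutane-1,3-dicarboxylate F1. Iodide 4 is borylated (bis(pinacolato)diboron, PdCl2(dppf), KOAc) to 2-[4-(benzyloxy)-3-methoxyphenyl]-4,4,5,5-tetramethyl-1,3,2-dioxaborolane F2. The established amide-directed enantioselective β-C–H arylation of 1-substituted cyclobutanecarboxamides (Pd(OAc)2, chiral mono-N-protected amino-acid hydroxamate ligand, Ag2CO3, benzoquinone, t-AmylOH, 70 °C) joins them to dimethyl (1R,2S)-2-[4-(benzyloxy)-3-methoxyphenyl]-1-{[2,3,5,6-tetrafluoro-4-(trifluoromethyl)phenyl]carbamoyl}cyclobutane-1,3-dicarboxylate F3, with the aryl cis to the amide. Boc2O/DMAP gives the N-Boc imide of F3 F4, NaBH4 cleaves it reductively to dimethyl (1R,2S)-2-[4-(benzyloxy)-3-methoxyphenyl]-1-(hydroxymethyl)cyclobutane-1,3-dicarboxylate F5, and Dess–Martin oxidation gives 13.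

Step 10 (new method; alkenyl iodides are untested under transient-imine direction). The fallback uses known chemistry, sets out from 13 and returns at 15. Pinnick oxidation (NaClO2, NaH2PO4, 2-methylbut-2-ene) gives (1R,2S)-2-[4-(benzyloxy)-3-methoxyphenyl]-1,3-bis(methoxycarbonyl)cyclobutane-1-carboxylic acid F6. Coupling with quinolin-8-amine through the acid chloride gives dimethyl (1R,2S)-2-[4-(benzyloxy)-3-methoxyphenyl]-1-(quinolin-8-ylcarbamoyl)cyclobutane-1,3-dicarboxylate F7. The known 8-aminoquinoline-directed alkenylation of cyclobutane C–H bonds with an alkenyl iodide (Pd(OAc)2, AgOAc, 14, 80–100 °C) gives dimethyl (1R,2S,4S)-2-[4-(benzyloxy)-3-methoxyphenyl]-4-ethenyl-1-(quinolin-8-ylcarbamoyl)cyclobutane-1,3-dicarboxylate F8. Boc2O/DMAP gives the N-Boc imide of F8 F9, NaBH4 gives dimethyl (1R,2S,4S)-2-[4-(benzyloxy)-3-methoxyphenyl]-4-ethenyl-1-(hydroxymethyl)cyclobutane-1,3-dicarboxylate F10, and Dess–Martin oxidation gives 15.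

Step 23 (SN2 displacement at a hindered secondary carbinol by an α-quaternary carboxylate that is also an amino-acid zwitterion). The fallback sets out from 30 (with 32) and returns at 33. Alcohol 30 is inverted by a Mitsunobu reaction with the small, acidic 4-nitrobenzoic acid to (4R,4aR,6R,7R,7aS)-2,4,7-trimethyloctahydro-1H-cyclopenta[c]pyridin-6-yl 4-nitrobenzoate F11. K2CO3/MeOH frees (4R,4aR,6R,7R,7aS)-2,4,7-trimethyloctahydro-1H-cyclopenta[c]pyridin-6-ol F12. Acid 32 is converted with 1-chloro-N,N,2-trimethylprop-1-en-1-amine (CH2Cl2, 0→25 °C) into the C1 acid chloride of 32 F13. The lithium alkoxide of F12 (LiN(SiMe3)2, THF, −78→0 °C) is then acylated by F13, with retention at C6, to give 33.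

## Further compounds

F1 | step 9 | dimethyl 1-{[2,3,5,6-tetrafluoro-4-(trifluoromethyl)phenyl]carbamoyl}cyclobutane-1,3-dicarboxylate | O=C(Nc1c(F)c(F)c(C(F)(F)F)c(F)c1F)C1(CC(C1)C(=O)OC)C(=O)OC
F2 | step 9 | 2-[4-(benzyloxy)-3-methoxyphenyl]-4,4,5,5-tetramethyl-1,3,2-dioxaborolane | COc1cc(B2OC(C)(C)C(C)(C)O2)ccc1OCc1ccccc1
F3 | step 9 | dimethyl (1R,2S)-2-[4-(benzyloxy)-3-methoxyphenyl]-1-{[2,3,5,6-tetrafluoro-4-(trifluoromethyl)phenyl]carbamoyl}cyclobutane-1,3-dicarboxylate | COc1cc([C@@H]2C(C(=O)OC)C[C@@]2(C(=O)Nc3c(F)c(F)c(C(F)(F)F)c(F)c3F)C(=O)OC)ccc1OCc1ccccc1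
F4 | step 9 | N-Boc imide of F3 | COc1cc([C@@H]2C(C(=O)OC)C[C@@]2(C(=O)N(C(=O)OC(C)(C)C)c3c(F)c(F)c(C(F)(F)F)c(F)c3F)C(=O)OC)ccc1OCc1ccccc1
F5 | step 9 | dimethyl (1R,2S)-2-[4-(benzyloxy)-3-methoxyphenyl]-1-(hydroxymethyl)cyclobutane-1,3-dicarboxylate | COc1cc([C@@H]2C(C(=O)OC)C[C@@]2(CO)C(=O)OC)ccc1OCc1ccccc1
F6 | step 10 | (1R,2S)-2-[4-(benzyloxy)-3-methoxyphenyl]-1,3-bis(methoxycarbonyl)cyclobutane-1-carboxylic acid | COc1cc([C@@H]2C(C(=O)OC)C[C@@]2(C(=O)O)C(=O)OC)ccc1OCc1ccccc1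
F7 | step 10 | dimethyl (1R,2S)-2-[4-(benzyloxy)-3-methoxyphenyl]-1-(quinolin-8-ylcarbamoyl)cyclobutane-1,3-dicarboxylate | COc1cc([C@@H]2C(C(=O)OC)C[C@@]2(C(=O)Nc3cccc4cccnc34)C(=O)OC)ccc1OCc1ccccc1
F8 | step 10 | dimethyl (1R,2S,4S)-2-[4-(benzyloxy)-3-methoxyphenyl]-4-ethenyl-1-(quinolin-8-ylcarbamoyl)cyclobutane-1,3-dicarboxylate | COc1cc([C@@H]2C(C(=O)OC)[C@H](C=C)[C@@]2(C(=O)Nc3cccc4cccnc34)C(=O)OC)ccc1OCc1ccccc1
F9 | step 10 | N-Boc imide of F8 | COc1cc([C@@H]2C(C(=O)OC)[C@H](C=C)[C@@]2(C(=O)N(C(=O)OC(C)(C)C)c3cccc4cccnc34)C(=O)OC)ccc1OCc1ccccc1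
F10 | step 10 | dimethyl (1R,2S,4S)-2-[4-(benzyloxy)-3-methoxyphenyl]-4-ethenyl-1-(hydroxymethyl)cyclobutane-1,3-dicarboxylate | COc1cc([C@@H]2C(C(=O)OC)[C@H](C=C)[C@@]2(CO)C(=O)OC)ccc1OCc1ccccc1
F11 | step 23 | (4R,4aR,6R,7R,7aS)-2,4,7-trimethyloctahydro-1H-cyclopenta[c]pyridin-6-yl 4-nitrobenzoate | O=C(O[C@@H]1C[C@H]2[C@H](CN(C)C[C@@H]2C)[C@H]1C)c1ccc(cc1)[N+](=O)[O-]
F12 | step 23 | (4R,4aR,6R,7R,7aS)-2,4,7-trimethyloctahydro-1H-cyclopenta[c]pyridin-6-ol | O[C@@H]1C[C@H]2[C@H](CN(C)C[C@@H]2C)[C@H]1C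
F13 | step 23 | C1 acid chloride of 32: (4R,4aR,6R,7R,7aS)-2,4,7-trimethyloctahydro-1H-cyclopenta[c]pyridin-6-yl (1S,2S,3R,4S)-2-[4-(benzyloxy)-3-methoxyphenyl]-3-(chlorocarbonyl)-4-ethenyl-3-methylcyclobutane-1-carboxylate | COc1cc([C@@H]2[C@@H](C(=O)O[C@@H]3C[C@H]4[C@H](CN(C)C[C@@H]4C)[C@H]3C)[C@H](C=C)[C@@]2(C)C(=O)Cl)ccc1OCc1ccccc1
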